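The numbers in the tables were computed for an exercise, and the scatter is random.

The equivalent is the unit to watch: oak, maple and cedar differ in their equivalents of E, and so do the two earlier runs.

| setting | dusk | summer | oak | maple | cedar |
|---|---|---|---|---|---|
| L | 20 mM | 20 mM | 20 mM | 20 mM | 20 mM |
| E | 1.4 equiv | 2.5 equiv | 1.10 equiv | 1.30 equiv | 1.60 equiv |
| remark | run made earlier | run made earlier |  |  |  |
| time |  |  | 4.0 d | 4.0 d | 4.0 d |

| run | time / h | L / % | Z / % |
|---|---|---|---|
| dusk | 4.00 | 98.4 | 3.6 |
| dusk | 6.00 | 98.1 | 1.3 |
| dusk | 8.00 | 96.0 | 3.3 |
| dusk | 15.0 | 87.3 | 13.6 |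
| dusk | 20.0 | 78.2 | 19.5 |
| dusk | 30.0 | 68.8 | 31.7 |
| dusk | 50.0 | 59.1 | 40.5 |
| summer | 2.50 | 98.6 | 4.2 |
| summer | 8.00 | 84.4 | 17.5 |
| summer | 15.0 | 49.1 | 52.6 |
| summer | 20.0 | 33.7 | 68.4 |
| summer | 30.0 | 15.6 | 83.8 |
| summer | 40.0 | 12.1 | 88.9 |
| summer | 50.0 | 11.0 | 87.9 |

(standard deviation of a reading: 1 percentage point)

1. which of these there is most of at the end, counted by the L in it, oak (L / Z)
2. which of these there is most of at the end, counted by the L in it, maple (L / Z)
3. which of these there is most of at the end, counted by the L in it, cedar (L / Z)
4. amount of the one of these that there is most of at the end, in percent of the L charged, oak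
5. amount of the one of these that there is most of at the end, in percent of the L charged, maple
6. amount of the one of these that there is most of at the end, in percent of the L charged, cedar

- the earlier runs were read with a standard deviation of 1 percentage point
- steps that have been proposed: L + E + Z -> 2 Z; L + E -> Z; E -> D

Amounts are fractions of the L charged: l as L, z as Z, d as E lost to D, r as E unused, e as E charged. Each proposed step to Z spends one E per Z gained, so:

l + z = 1
e = z + d + r

The runs form a ladder. On the first rung, dusk shows little: z reads 0.0330 at 8.00 h. On the second, summer's z climbs 0.0242 /h up to 8.00 h, then 0.0501 /h up to 15.0 h, twice as fast, the mark of autocatalysis. On the third, summer stalls near z = 0.879 with l = 0.110 unused, so E has left by another way: taking r as small, d is 1.62, more than z. On the slowest, dusk still rises from 0.317 at 30.0 h to 0.405 at 50.0 h. The asked 4.0 d is twice that last reading; as an assumption of this reckoning, the flasks have stopped by then, and dusk's last reading stands in for its end although dusk was still rising.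

The quantity to carry is the marginal yield m, the part of each further equivalent of E that ends as Z rather than D, read as a straight line between the runs:

m = (0.879 − 0.405) / (2.5 − 1.4) = 0.431
z = z(dusk) + m · (e − e(dusk))

This reckoning gives z = 0.276 for oak, 0.362 for maple and 0.491 for cedar. Oak and maple therefore end mostly L. Cedar lands 0.88 percentage points below an even split, less than the scatter of one reading, so the line leans to L there without really calling it.

The forecast says oak L at 71%, maple L at 61.5% and cedar Z at 53%, and so parts from the line on cedar. Its reading of the curves: “Both runs stall with L left, so E is also being lost through E → D.”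

The flasks end with oak L at 73.0%, maple L at 63.1% and cedar Z at 52.6%, so the forecast held, cedar by 2.6 points over even.

    L + E + Z → 2 Z (k = 460 /M²/h)
    L + E → Z (k = 0.0900 /M/h)
    E → D (k = 0.0420 /h)

In oak, E has a half-life of 0.69 d by the path to D alone, shorter than the 4.0 d asked. At 4.00 d, with E at 0.107% of its charge, the half-life of L by L + E + Z → 2 Z in oak stands at 490 d, longer than that time. From oak to cedar, m reads 0.512, steeper than the line.

On oak's neighbour with 2.80 equiv of E, m gives z = 1.01, above what l + z allows, so the line runs past its ceiling there. After 4.00 d that neighbour gives z = 0.968 and l = 0.0320.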